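## Retrosynthetic overview

- **Ring labels.** The rings run along the chain as A (3,5-dihydroxyphenoxy end), B, C, D and E (2,4,6-trihydroxyphenoxy end). In ring A, C-1 bears the ether O to B. In rings B, D and E, C-1 is the ether carbon lying between two oxygenated carbons (it bears O–A, O–C and O–D respectively). In ring C, C-1 bears O–B and C-4 bears O–D.
- **Feature.** The hydroxyls on C-5 of ring A and on C-4 of rings B, D and E sit on the only carbons of those rings whose two neighbours are both C–H. C-3 and C-5 of ring C are each wedged between two oxygens. These four C–O bonds are therefore disconnected last, back to C–H (15 ⇒ 14 ⇒ 12).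
- **Central cut.** Pentamer 12 is cut at the C-4(ring C)–O bond into ABC bromide 7 and DE phenol 11 (Ullmann ether synthesis).
- **Halves.** Both halves come from one electrophile, 2-fluoro-6-methoxybenzaldehyde. SNAr with a 2,6-dimethoxyphenol makes the B–O–C or D–O–E bond, Baeyer–Villiger oxidation turns CHO into the flanked OH, and ring A is added to 5 by Chan–Lam coupling.
- **Rings.** No ring is formed at any stage, since all five benzene rings are bought. They are joined in the order C+B, then A; E+D; then ABC+DE.

Key step: step 7

Remark: the target has no stereocentre and its diaryl ether axes carry only small ortho groups and should rotate freely, so it is achiral and no enantiomer has to be selected.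

## Route

Step 1
Reactants: 1 4-bromo-2,6-dimethoxyphenol; 2 2-fluoro-6-methoxybenzaldehyde
Product: 3 2-(4-bromo-2,6-dimethoxyphenoxy)-6-methoxybenzaldehyde
Conditions: Cs2CO3 (1.5 equiv), DMSO, 100 °C
Reagents that add atoms: none
Why: This is a nucleophilic aromatic substitution (SNAr) in which the ortho formyl group stabilises the Meisenheimer adduct at the C–F carbon, the methoxy group of 2 is meta to fluorine and does not deactivate that carbon, and the aryl bromide of 1 is inert in the absence of a metal.

Step 2
Reactants: 3 2-(4-bromo-2,6-dimethoxyphenoxy)-6-methoxybenzaldehyde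
Product: 5 2-(4-bromo-2,6-dimethoxyphenoxy)-6-methoxyphenol, via aryl formate 4 (not isolated)
Conditions: mCPBA (1.3 equiv), CH2Cl2, 0 °C → rt; aq NaHCO3/Na2S2O3 wash; then K2CO3 (cat.), MeOH, rt
Reagents that add atoms: mCPBA, OOC(=O)c1cccc(Cl)c1
Why: In this Baeyer–Villiger oxidation of an electron-rich benzaldehyde (Dakin-type outcome) the aryl group with two ortho oxygen donors migrates in the Criegee adduct in preference to hydride, and the labile formate is removed by methanolysis without touching bromide or ethers.

Step 3
Reactants: 5 2-(4-bromo-2,6-dimethoxyphenoxy)-6-methoxyphenol; 6 3-methoxyphenylboronic acid (2.5 equiv)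
Product: 7 5-bromo-1,3-dimethoxy-2-[3-methoxy-2-(3-methoxyphenoxy)phenoxy]benzene (ABC bromide)
Conditions: Cu(OAc)2 (2 equiv), pyridine (5 equiv), 4 Å MS, CH2Cl2, dry air, rt
Reagents that add atoms: none
Why: The Chan–Lam–Evans oxidative coupling proceeds by boron-to-copper transmetalation and C–O reductive elimination from an aryl copper(III) phenoxide at room temperature, a regime that accepts 2,6-disubstituted phenols and leaves the aryl bromide untouched, so 5 cannot couple with itself.

Step 4
Reactants: 8 2,6-dimethoxyphenol; 2 2-fluoro-6-methoxybenzaldehyde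
Product: 9 2-(2,6-dimethoxyphenoxy)-6-methoxybenzaldehyde
Conditions: Cs2CO3 (1.5 equiv), DMSO, 100 °C
Reagents that add atoms: none
Why: This is the same formyl-activated SNAr as in step 1, here with the somewhat more nucleophilic bromine-free phenoxide.

Step 5
Reactants: 9 2-(2,6-dimethoxyphenoxy)-6-methoxybenzaldehyde
Product: 11 2-(2,6-dimethoxyphenoxy)-6-methoxyphenol (DE phenol), via aryl formate 10 (not isolated)
Conditions: mCPBA (1.3 equiv), CH2Cl2, 0 °C → rt; aq NaHCO3/Na2S2O3 wash; then K2CO3 (cat.), MeOH, rt
Reagents that add atoms: mCPBA, OOC(=O)c1cccc(Cl)c1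
Why: This is a Baeyer–Villiger oxidation and formate methanolysis as in step 2, with aryl migration again favoured by the two ortho oxygen substituents.

Step 6
Reactants: 7 ABC bromide; 11 DE phenol (1.2 equiv)
Product: 12 1,3-dimethoxy-5-[2-(2,6-dimethoxyphenoxy)-6-methoxyphenoxy]-2-[3-methoxy-2-(3-methoxyphenoxy)phenoxy]benzene (tetra-deoxy pentamer heptamethyl ether)
Conditions: CuI (20 mol %), picolinic acid (40 mol %), K3PO4 (2 equiv), DMSO, 100 °C, Ar
Reagents that add atoms: none
Why: In this ligand-accelerated Ullmann diaryl ether synthesis the C–Br carbon of 7 has two hydrogen neighbours, so all the steric load lies on the phenoxide, which is the case the CuI/picolinic acid/K3PO4/DMSO system is known to handle.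

Step 7
Reactants: 12 tetra-deoxy pentamer heptamethyl ether
Product: 14 tetraphenol heptamethyl ether of the target, via tetrakis(pinacol boronate) 13 (not isolated)
Conditions: [Ir(OMe)(cod)]2 (5 mol %), dtbpy (10 mol %), B2pin2 (6 equiv), THF, 80 °C (sealed), Ar; volatiles removed; then 30% aq H2O2, 1 M NaOH, THF, 0 °C, Ar; aq Na2S2O3/NH4Cl work-up
Reagents that add atoms: bis(pinacolato)diboron, CC1(C)OB(OC1(C)C)B1OC(C)(C)C(C)(C)O1 (boryl groups of 13); hydrogen peroxide, OO (the four new oxygens of 14)
Why: The dtbpy-ligated iridium(III) tris(boryl) complex cleaves an arene C–H bond and releases the aryl boronate by C–B reductive elimination, after which hydroperoxide adds to each boron and triggers a 1,2-shift of the aryl group from boron to oxygen, so every C–B bond becomes a C–O bond at the same carbon. The closest known reaction type is the one-pot iridium-catalysed arene C–H borylation/oxidation route to meta-substituted phenols, together with the known multiple borylations of polyarenes, and here it is simply run four times on one molecule. No ring is closed and no stereocentre is made. The selectivity needed is site selectivity within and between the rings, and it rests on sterics alone, because the crowded catalyst avoids C–H bonds next to a substituent and 12 offers exactly four C–H bonds with two hydrogen neighbours, namely C-5 of ring A (1,3-pattern) and C-4 of rings B, D and E (1,2,3-pattern). Both C–H bonds of ring C lie between a methoxy and an aryloxy group, and after each borylation the remaining C–H bonds of that ring are flanked on both sides too, so excess boron reagent can be used to push all four sites to completion without overborylation. Methyl and diaryl ethers are inert to both stages, and cold, brief, basic peroxide under argon is preferred to Oxone in order to spare the electron-rich phenols formed.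

Step 8
Reactants: 14 tetraphenol heptamethyl ether of the target
Product: 15 target CNP0018313.0 (undecahydroxy pentamer)
Conditions: BBr3 (25 equiv, 1 M in CH2Cl2), CH2Cl2, −78 °C → rt, Ar; ice/water quench; EtOAc extraction under Ar
Reagents that add atoms: none
Why: In this Lewis-acid aryl methyl ether cleavage BBr3 binds each methoxy oxygen and bromide attacks the methyl carbon in an SN2 sense, whereas the four diaryl ether oxygens offer no sp3 carbon and stay intact, and the aqueous quench frees all eleven phenols.

## Compound list

1 | 4-bromo-2,6-dimethoxyphenol | COc1cc(Br)cc(OC)c1O | starting material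
2 | 2-fluoro-6-methoxybenzaldehyde | COc1cccc(F)c1C=O | starting material
3 | 2-(4-bromo-2,6-dimethoxyphenoxy)-6-methoxybenzaldehyde | COc1cccc(Oc2c(OC)cc(Br)cc2OC)c1C=O | intermediate
4 | 2-(4-bromo-2,6-dimethoxyphenoxy)-6-methoxyphenyl formate (not isolated) | COc1cccc(Oc2c(OC)cc(Br)cc2OC)c1OC=O | intermediate
5 | 2-(4-bromo-2,6-dimethoxyphenoxy)-6-methoxyphenol | COc1cccc(Oc2c(OC)cc(Br)cc2OC)c1O | intermediate
6 | 3-methoxyphenylboronic acid | COc1cccc(B(O)O)c1 | starting material
7 | 5-bromo-1,3-dimethoxy-2-[3-methoxy-2-(3-methoxyphenoxy)phenoxy]benzene (ABC bromide) | COc1cccc(Oc2c(OC)cccc2Oc2c(OC)cc(Br)cc2OC)c1 | intermediate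
8 | 2,6-dimethoxyphenol | COc1cccc(OC)c1O | starting material
9 | 2-(2,6-dimethoxyphenoxy)-6-methoxybenzaldehyde | COc1cccc(Oc2c(OC)cccc2OC)c1C=O | intermediate
10 | 2-(2,6-dimethoxyphenoxy)-6-methoxyphenyl formate (not isolated) | COc1cccc(Oc2c(OC)cccc2OC)c1OC=O | intermediate
11 | 2-(2,6-dimethoxyphenoxy)-6-methoxyphenol (DE phenol) | COc1cccc(Oc2c(OC)cccc2OC)c1O | intermediate
12 | tetra-deoxy pentamer heptamethyl ether | COc1cccc(Oc2c(OC)cccc2Oc2c(OC)cc(Oc3c(OC)cccc3Oc3c(OC)cccc3OC)cc2OC)c1 | intermediate
13 | tetrakis(pinacol boronate) of 12, boron on C-5 of ring A and C-4 of rings B, D, E (not isolated) | COc1cc(B2OC(C)(C)C(C)(C)O2)cc(Oc2c(OC)cc(B3OC(C)(C)C(C)(C)O3)cc2Oc2c(OC)cc(Oc3c(OC)cc(B4OC(C)(C)C(C)(C)O4)cc3Oc3c(OC)cc(B4OC(C)(C)C(C)(C)O4)cc3OC)cc2OC)c1 | intermediate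
14 | tetraphenol heptamethyl ether of the target | COc1cc(O)cc(Oc2c(OC)cc(O)cc2Oc2c(OC)cc(Oc3c(OC)cc(O)cc3Oc3c(OC)cc(O)cc3OC)cc2OC)c1 | intermediate
15 | CNP0018313.0 (achiral) | Oc1cc(O)cc(Oc2c(O)cc(O)cc2Oc2c(O)cc(Oc3c(O)cc(O)cc3Oc3c(O)cc(O)cc3O)cc2O)c1 | target

## Step count and risks

Total step count: 8. Longest linear sequence: 6 (steps 1, 2, 3, 6, 7, 8).

Steps most likely to fail:

1. **Step 7.**
   - Risk: the catalyst may decay on this electron-rich, slowly reacting substrate before all four rings have reacted. A small amount of attack next to a methoxy group on any one ring multiplies over four rings. Both effects would give hard-to-separate mixtures of differently oxygenated material. The phenols may also be overoxidised during the peroxide stage.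
   - Fallback: the fourfold event is split into two twofold ones, each purified on a smaller molecule. It sets out from 7, where the aryl bromide is tolerated and ring C stays blocked.
     - The same iridium borylation should give the bromo bis(boronate) F1, which is oxidised in the same pot to the bromo diphenol F2.
     - MeI/K2CO3 in acetone caps both phenols to give the bromo hexamethyl ether F3.
     - Ullmann coupling with 11 under the conditions of step 6 gives the dideoxy pentamer nonamethyl ether F4, in which only rings D and E keep an open C–H.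
     - A second twofold borylation gives the pentamer bis(boronate) F5 and, after peroxide, the diphenol nonamethyl ether F6.
     - BBr3 removes nine methyl groups from F6, which comes back to the route at 15.

2. **Step 6.**
   - Risk: activation of the electron-rich C–Br bond may be sluggish at the temperature the doubly flanked phenoxide needs. That would allow protodebromination and stalling.
   - Fallback: the polarity of ring C is reversed. It sets out from 7, which is converted by palladium-catalysed borylation with tetrahydroxydiboron (XPhos Pd G2, KOAc, EtOH, 80 °C) into the ABC boronic acid F7. F7 is joined to 11 by Chan–Lam–Evans coupling (Cu(OAc)2, pyridine, 4 Å MS, CH2Cl2, air, rt). No C–Br activation is then needed, and the route is rejoined at 12.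

3. **Step 3.**
   - Risk: binding of the crowded phenol (methoxy on one side, a bulky aryloxy on the other) to copper may be slow. The boronic acid would then be consumed by protodeboronation, homocoupling and oxidation to the phenol.
   - Fallback: an electrophilic aryl donor is used without any metal. 3-Iodoanisole is oxidised with mCPBA/TsOH·H2O in MeCN to the hydroxy(tosyloxy)iodoarene F8. F8 is condensed in the same pot with 1,3,5-trimethoxybenzene to give (3-methoxyphenyl)(2,4,6-trimethoxyphenyl)iodonium tosylate F9. Setting out from 5, treatment with F9 and K2CO3 in toluene at 60 °C transfers the less electron-rich 3-methoxyphenyl group by ligand coupling at iodine(III). This reaction type tolerates two ortho substituents and aryl bromides, and it comes back to the route at 7.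

## Further compounds

F1 | step 7 | bromo bis(boronate) of 7, boron on C-5 of ring A and C-4 of ring B (not isolated) | COc1cc(B2OC(C)(C)C(C)(C)O2)cc(Oc2c(OC)cc(B3OC(C)(C)C(C)(C)O3)cc2Oc2c(OC)cc(Br)cc2OC)c1
F2 | step 7 | bromo diphenol | COc1cc(O)cc(Oc2c(OC)cc(O)cc2Oc2c(OC)cc(Br)cc2OC)c1
F3 | step 7 | bromo hexamethyl ether | COc1cc(OC)cc(Oc2c(OC)cc(OC)cc2Oc2c(OC)cc(Br)cc2OC)c1
F4 | step 7 | dideoxy pentamer nonamethyl ether | COc1cc(OC)cc(Oc2c(OC)cc(OC)cc2Oc2c(OC)cc(Oc3c(OC)cccc3Oc3c(OC)cccc3OC)cc2OC)c1
F5 | step 7 | pentamer bis(boronate), boron on C-4 of rings D and E (not isolated) | COc1cc(OC)cc(Oc2c(OC)cc(OC)cc2Oc2c(OC)cc(Oc3c(OC)cc(B4OC(C)(C)C(C)(C)O4)cc3Oc3c(OC)cc(B4OC(C)(C)C(C)(C)O4)cc3OC)cc2OC)c1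
F6 | step 7 | diphenol nonamethyl ether | COc1cc(OC)cc(Oc2c(OC)cc(OC)cc2Oc2c(OC)cc(Oc3c(OC)cc(O)cc3Oc3c(OC)cc(O)cc3OC)cc2OC)c1
F7 | step 6 | ABC boronic acid | COc1cccc(Oc2c(OC)cccc2Oc2c(OC)cc(B(O)O)cc2OC)c1
F8 | step 3 | 1-[hydroxy(tosyloxy)-λ3-iodanyl]-3-methoxybenzene (not isolated) | COc1cccc(I(O)OS(=O)(=O)c2ccc(C)cc2)c1
F9 | step 3 | (3-methoxyphenyl)(2,4,6-trimethoxyphenyl)iodonium tosylate | COc1cccc([I+]c2c(OC)cc(OC)cc2OC)c1.Cc1ccc(S(=O)(=O)[O-])cc1
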